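Numbers refer to the compound list after the steps; C1'–C5' are the chain carbons counted from C5.

## Analysis of the target

Target 23 is a 5,6,7,8-tetrahydroquinoline 1-oxide. Its pyridine ring is fully substituted (C2 methyl, C3 and C4 methoxy) and is fused through C4a and C8a to a saturated six-membered carbocycle (C5–C8). The only stereocentre is C5 (R), a benzylic methine that carries the 5-phenylpentyl chain and lies peri to the C4 methoxy group. With no second stereocentre to relay from, the configuration has to come from a catalyst. The N-oxide would not survive hydrogenation, low-valent metals or radical reduction, so it belongs at the very end. The 4-methoxy group can be cleaved to the pyridone by hot halide or acid, and the C2 methyl and C8 methylene are picoline-type C–H acids. The difficulty is that C5 is flanked only by an aryl carbon, a ring methylene and an unfunctionalised chain, so nothing in the target marks how to build it selectively, and the five different pyridine substituents must be placed without ambiguity. The plan rests on one feature: C5 is bonded to C4a, C6 and C1', which is the pattern of the branched carbon of a 1-arylallyl unit, with C1'=C2' as a vinyl group and C6 as a carbon nucleophile.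

## Retrosynthetic reasoning

**N–O bond.** The N-oxide of 23 is removed first, leading to pyridine 22. This leaves the most fragile group to a final chemoselective oxidation of a molecule with no other oxidisable site.

**C6 carboxyl groups.** C6 of 22 is a plain methylene, but it can only act as a nucleophile if it carries acidifying groups. Two carboxyl groups are therefore put back on C6, giving monoacid 20 and, behind it, diester 18. The forward direction has to erase both. One leaves by hydrolysis and thermal decarboxylation, the other by radical decarboxylation, and neither touches C5.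

**C1'=C2' bond.** The chain of 18 is cut between C1' and C2' after introducing a double bond there (alkene 17). This leads to the vinyl compound 15 and the terminal alkene 16, to be joined by cross-metathesis and hydrogenated. The cut is made here because a vinyl group at C5 is exactly what a branched-selective allylic substitution leaves behind.

**C5–C6 bond (key disconnection).** Cutting C5–C6 in 15 opens the carbocycle to the allylic carbonate 14, in which the malonate carbon is tethered to pyridine C2 and the cinnamyl-type carbonate sits on pyridine C3. This is the only ring bond whose formation creates the stereocentre, and closure at the aryl-bearing allyl terminus gives a six-membered ring while closure at the other terminus would give an eight-membered one. The forward reaction must ionise the carbonate, choose one face of the allyl unit and join C6 to C5.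

**Carbonate and aryl–alkenyl bond.** Carbonate 14 comes from alcohol 13, which comes from silyl ether 12. The bond between the pyridine and the propenyl group is cut to give bromide 10 and the (E)-alkenyl boronate 11, whose geometry is carried over.

**Malonate side chain.** The bond between the malonate carbon and the ethylene bridge of 10 is cut in the sense of a conjugate addition, giving the 2-vinylpyridine 8 and dimethyl malonate 9. The vinyl group of 8 is then disconnected from the ring, giving the bromo iodide 6 and vinyl boronate 7. The two different halogens let the two cross-couplings be run in a fixed order.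

**Halogens and the C4 methoxy group.** The iodine of 6 goes back to the only ring C–H of bromide 4. The C4 methoxy group of 4 goes back to chloride 3 and pyridone 2. The bromine goes back to the commercial pyridone 1, which already holds the methyl group, the C3 methoxy group and the C4 oxygen in the right places.

## Alternatives that were turned down

**Alternative 1:** The heteroaromatic ring itself is disconnected. The target is traced to the 4-pyranone (5R)-3-methoxy-2-methyl-5-(5-phenylpentyl)-5,6,7,8-tetrahydro-4H-chromen-4-one A1, cut at C4–C4a and O–C8a. In the forward step, thermolysis of 5-methoxy-2,2,6-trimethyl-4H-1,3-dioxin-4-one A2 releases the acylketene 2-methoxybut-1-ene-1,3-dione A3. A3 adds across the regiodefined silyl enol ether trimethyl{[(3R)-3-(5-phenylpentyl)cyclohex-1-en-1-yl]oxy}silane A4 and, after loss of silanol, closes the pyranone.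
- For it: C5 would be set early by an asymmetric conjugate addition with enolate trapping, one of the most dependable asymmetric reactions. The methyl, methoxy and carbonyl groups arrive in one piece. The sequence is clearly shorter than the one chosen here, and on step economy and robustness of the stereocentre it is the stronger plan.
- Against it: the cycloaddition has to engage the enol ether carbon next to the branching C5, at temperatures where acylketenes dimerise and silyl enol ethers can migrate. An α-alkoxy acylketene is a less explored partner. After the annulation, oxygen must be exchanged for nitrogen on a fully substituted, fused pyranone. The C4 oxygen must then be converted to methoxy by chlorination and substitution at a position crowded by the C5 substituent and no longer activated.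
- In comparison, the chosen plan offers a pyridine core bought with its oxygen pattern in place and each later bond made by predictable polar or cross-coupling chemistry, and its one uncertain step has its regiochemistry enforced by ring size.

**Alternative 2:** The whole carbocycle is annulated onto a pyridine in one palladium-relay step. C8–C8a and C4a–C5 are cut, giving 5-iodo-3,4-dimethoxy-2-methylpyridine A6 and ethyl (2E)-6-bromohex-2-enoate A7. In the forward Catellani reaction, the aryl iodide is alkylated at its free ortho position through a bicyclic-olefin palladacycle, and a terminating Heck closure then gives ethyl (2E)-2-(3,4-dimethoxy-2-methyl-7,8-dihydroquinolin-5(6H)-ylidene)acetate A5.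
- For it: two C–C bonds and the ring form in one operation from an iodide three steps from the same pyridone, and no activating group has to be removed afterwards. On ring-forming economy it is stronger than the chosen plan.
- Against it: A5 is achiral, so C5 must be set in a separate asymmetric conjugate reduction of a hindered exocyclic β,β-disubstituted enoate lying peri to the methoxy group. The exocyclic alkene can slip into the ring under palladium hydride. The ortho palladation must occur at the carbon α to a free pyridine nitrogen, which can bind divalent palladium. The ester stub then needs three further steps to become the chain.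
- In comparison, the chosen plan joins ring closure and stereo-induction in one catalyst-controlled event and leaves a vinyl group that one metathesis turns into the chain.

**Alternative 3:** The C6–C7 bond is cut as an alkene, leading to the triene 3,4-dimethoxy-2-methyl-5-(penta-1,4-dien-3-yl)-6-(prop-2-en-1-yl)pyridine A9. In the forward step a chiral molybdenum imido alkylidene of the type Mo(NAr)(CHCMe2Ph)(biaryloxide) closes one of the two enantiotopic vinyl groups onto the allyl group. The product is (5R)-5-ethenyl-3,4-dimethoxy-2-methyl-5,8-dihydroquinoline A8.
- For it: ring and stereocentre are made in one catalytic step, as in the chosen plan, and A8 already has the vinyl handle. There are no carboxyl groups to erase, which saves the three-step removal needed here, so it is stronger on that point.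
- Against it: A9 contains a bis-allylic, benzylic methine ortho to a methoxy group. It is hard to make in branched form and isomerises easily into conjugation. The molybdenum catalysts are sensitive to air and to Lewis-basic nitrogen. A8 is a 5,8-dihydroquinoline whose C5–H is doubly allylic and benzylic, so aromatisation or alkene migration would erase the stereocentre.
- In comparison, the chosen plan accepts extra steps for a precursor assembled by cross-coupling and for intermediates that are not prone to aromatise.

Key step: step 10

Assumption: the (Sa,S,S) phosphoramidite is taken to place iridium on the Re face of C5 in 14, so that C6 adds to the Si face and gives 5S; this sense is assigned by analogy with aryl-substituted allyl carbonates and could not be confirmed here; should it be the reverse, the (Ra,R,R) ligand is used with no other change.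

## Steps

Step 1
Reactants: 1 3-methoxy-2-methylpyridin-4(1H)-one
Product: 2 5-bromo-3-methoxy-2-methylpyridin-4(1H)-one
Conditions: NBS (1.05 equiv), DMF, 0 °C to rt, dark
Reagents that add atoms: N-bromosuccinimide, O=C1CCC(=O)N1Br
Why: Electrophilic bromination of the vinylogous amide; C5 is the only free carbon α to the carbonyl and β to nitrogen, and ionic conditions in the dark leave the methyl group alone.

Step 2
Reactants: 2 5-bromo-3-methoxy-2-methylpyridin-4(1H)-one
Product: 3 5-bromo-4-chloro-3-methoxy-2-methylpyridine
Conditions: POCl3 (neat), 95 °C; aqueous work-up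
Reagents that add atoms: phosphoryl chloride, O=P(Cl)(Cl)Cl
Why: Deoxychlorination of a 4-pyridone through its O-phosphorylated pyridinium, which chloride attacks at C4; the bromide at the β-position is not activated towards exchange.

Step 3
Reactants: 3 5-bromo-4-chloro-3-methoxy-2-methylpyridine
Product: 4 5-bromo-3,4-dimethoxy-2-methylpyridine
Conditions: NaOMe (3 equiv), MeOH, 80 °C (sealed vessel)
Reagents that add atoms: sodium methoxide, [Na+].[O-]C
Why: Nucleophilic aromatic substitution at C4, para to the ring nitrogen, which takes up the negative charge of the adduct; the C5 bromide at a β-position has no such stabilisation and stays.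

Step 4
Reactants: 4 5-bromo-3,4-dimethoxy-2-methylpyridine
Product: 6 3-bromo-2-iodo-4,5-dimethoxy-6-methylpyridine, via 2-pyridylmagnesium chloride 5 (not isolated)
Conditions: TMPMgCl·LiCl (1.2 equiv), THF, −40 °C; then I2, −40 °C to rt
Reagents that add atoms: iodine, II
Why: Directed magnesiation with a hindered magnesium amide; the only ring hydrogen lies between the nitrogen and the bromine, which both acidify it and guide the base, and the arylmagnesium species is stable at low temperature and is iodinated at the same carbon.

Step 5
Reactants: 6 3-bromo-2-iodo-4,5-dimethoxy-6-methylpyridine; 7 2-ethenyl-4,4,5,5-tetramethyl-1,3,2-dioxaborolane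
Product: 8 3-bromo-2-ethenyl-4,5-dimethoxy-6-methylpyridine
Conditions: Pd(PPh3)4 (3 mol %), K2CO3, 1,4-dioxane/H2O, 60 °C
Reagents that add atoms: none
Why: Suzuki–Miyaura coupling; zerovalent palladium inserts into the weaker C–I bond α to nitrogen much faster than into the flanked C–Br bond, so the vinyl group enters at C2 only.

Step 6
Reactants: 8 3-bromo-2-ethenyl-4,5-dimethoxy-6-methylpyridine; 9 dimethyl malonate
Product: 10 dimethyl 2-[2-(3-bromo-4,5-dimethoxy-6-methylpyridin-2-yl)ethyl]propanedioate
Conditions: 9 (3 equiv), NaOMe (0.2 equiv), MeOH, 65 °C
Reagents that add atoms: none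
Why: Michael addition of the malonate anion to a 2-vinylpyridine, whose terminal carbon is electrophilic because the intermediate carbanion is delocalised onto the ring nitrogen; excess 9 suppresses double addition and the alkoxide matches the esters.

Step 7
Reactants: 10 dimethyl 2-[2-(3-bromo-4,5-dimethoxy-6-methylpyridin-2-yl)ethyl]propanedioate; 11 (E)-tert-butyldimethyl{[3-(4,4,5,5-tetramethyl-1,3,2-dioxaborolan-2-yl)prop-2-en-1-yl]oxy}silane
Product: 12 dimethyl 2-{2-[3-[(1E)-3-{[tert-butyl(dimethyl)silyl]oxy}prop-1-en-1-yl]-4,5-dimethoxy-6-methylpyridin-2-yl]ethyl}propanedioate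
Conditions: PdCl2(dppf) (5 mol %), K2CO3, 1,4-dioxane/H2O (5:1), 85 °C
Reagents that add atoms: none
Why: Suzuki–Miyaura coupling of the remaining bromide with an (E)-alkenyl boronate, which transfers the alkenyl group with retention of geometry; the bidentate ligand disfavours C-arylation of the malonate and the carbonate base is mild enough for the esters and the silyl ether.

Step 8
Reactants: 12 dimethyl 2-{2-[3-[(1E)-3-{[tert-butyl(dimethyl)silyl]oxy}prop-1-en-1-yl]-4,5-dimethoxy-6-methylpyridin-2-yl]ethyl}propanedioate
Product: 13 dimethyl 2-{2-[3-[(1E)-3-hydroxyprop-1-en-1-yl]-4,5-dimethoxy-6-methylpyridin-2-yl]ethyl}propanedioate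
Conditions: TBAF (1.2 equiv), AcOH (1.2 equiv), THF, 0 °C to rt
Reagents that add atoms: none
Why: Fluoride cleaves the Si–O bond, driven by the strong Si–F bond; buffering with acetic acid keeps the medium near neutral, so the malonate and its esters are not disturbed.

Step 9
Reactants: 13 dimethyl 2-{2-[3-[(1E)-3-hydroxyprop-1-en-1-yl]-4,5-dimethoxy-6-methylpyridin-2-yl]ethyl}propanedioate
Product: 14 dimethyl 2-{2-[4,5-dimethoxy-3-[(1E)-3-(methoxycarbonyloxy)prop-1-en-1-yl]-6-methylpyridin-2-yl]ethyl}propanedioate
Conditions: ClCO2Me (1.5 equiv), pyridine (3 equiv), CH2Cl2, 0 °C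
Reagents that add atoms: methyl chloroformate, COC(=O)Cl
Why: O-Acylation of the primary allylic alcohol with a chloroformate gives the methyl carbonate, a leaving group that ionises cleanly and supplies its own base in the next step; the malonate is not deprotonated by pyridine.

Step 10
Reactants: 14 dimethyl 2-{2-[4,5-dimethoxy-3-[(1E)-3-(methoxycarbonyloxy)prop-1-en-1-yl]-6-methylpyridin-2-yl]ethyl}propanedioate
Product: 15 dimethyl (5S)-5-ethenyl-3,4-dimethoxy-2-methyl-7,8-dihydroquinoline-6,6(5H)-dicarboxylate
Conditions: [Ir(cod)Cl]2 (2 mol %), (Sa)-1,1'-binaphthalene-2,2'-diyl N,N-bis[(S)-1-(2-methoxyphenyl)ethyl]phosphoramidite (4 mol %), TBD (8 mol %), THF, rt; then 14 (0.05 M), 50 °C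
Reagents that add atoms: none
Why: The cyclometalated monovalent iridium–phosphoramidite complex formed on activation with TBD ionises the carbonate of 14 with loss of CO2 and methoxide to give an allyl complex of trivalent iridium, and the methoxide deprotonates the malonate, so no external base is needed. The malonate carbon C6 then attacks the aryl-bearing allyl terminus C5 on the face opposite to iridium, forming C5–C6 and returning the monovalent catalyst. The closest known reaction type is the iridium-catalysed branched-selective asymmetric allylic alkylation of cinnamyl carbonates with malonates, in its intramolecular salt-free form that gives 2-vinyl carbocycles. The carbocycle closes in the 6-exo mode with C1' and C2' left outside the ring as the vinyl group; attack at the CH2 terminus would need an eight-membered ring holding an E-alkene, so the tether and the intrinsic preference of iridium for the substituted terminus point the same way. C5 is set by the catalyst alone: the ligand decides which face of the alkene carries iridium, and the (Sa,S,S) ligand is chosen so that C6 adds to the Si face of C5, which is 5S. The step needs enantioface selectivity on an allyl unit whose aryl group has two ortho substituents, which is why the ligand variant with ortho-methoxyphenyl groups is used; the ortho groups also twist the allyl unit out of the ring plane, which is the geometry the tethered nucleophile needs. Cyclisation must outrun intermolecular alkylation, which the dilution secures, and the pyridine nitrogen lies between a methyl group and the tether and should not bind iridium.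

Step 11
Reactants: 15 dimethyl (5S)-5-ethenyl-3,4-dimethoxy-2-methyl-7,8-dihydroquinoline-6,6(5H)-dicarboxylate; 16 5-phenylpent-1-ene
Product: 17 dimethyl (5S)-3,4-dimethoxy-2-methyl-5-[(1E)-5-phenylpent-1-en-1-yl]-7,8-dihydroquinoline-6,6(5H)-dicarboxylate
Conditions: 16 (5 equiv), RuCl2(H2IMes)(=CH-C6H4-2-OiPr) (second-generation Hoveyda–Grubbs catalyst, 10 mol %), 1,4-benzoquinone (10 mol %), CH2Cl2, 40 °C
Reagents that add atoms: none
Why: Olefin cross-metathesis; the hindered vinyl group of 15 does not homodimerise, the unhindered alkene 16 does so reversibly, and the ruthenium alkylidene funnels both into the E cross product with loss of ethene. Benzoquinone suppresses ruthenium hydride isomerisation that could move the alkene towards C5.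

Step 12
Reactants: 17 dimethyl (5S)-3,4-dimethoxy-2-methyl-5-[(1E)-5-phenylpent-1-en-1-yl]-7,8-dihydroquinoline-6,6(5H)-dicarboxylate
Product: 18 dimethyl (5S)-3,4-dimethoxy-2-methyl-5-(5-phenylpentyl)-7,8-dihydroquinoline-6,6(5H)-dicarboxylate
Conditions: H2 (1 atm), Pt/C (5 wt %), EtOAc, rt
Reagents that add atoms: none
Why: Heterogeneous hydrogenation of the disubstituted alkene; platinum is preferred to palladium because it causes little double-bond migration, which could otherwise reach C5 and erode the stereocentre, and under neutral conditions at 1 atm neither aromatic ring is reduced.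

Step 13
Reactants: 18 dimethyl (5S)-3,4-dimethoxy-2-methyl-5-(5-phenylpentyl)-7,8-dihydroquinoline-6,6(5H)-dicarboxylate
Product: 20 (5R)-3,4-dimethoxy-2-methyl-5-(5-phenylpentyl)-5,6,7,8-tetrahydroquinoline-6-carboxylic acid, via malonic diacid 19 (not isolated)
Conditions: KOH (10 equiv), MeOH/H2O (2:1), 80 °C; AcOH to pH 5; then DMSO, 130 °C
Reagents that add atoms: potassium hydroxide, [K+].[OH-]
Why: Saponification of both methyl esters, then thermal decarboxylation of the gem-dicarboxylic acid through a cyclic six-membered transition state (end-game of the malonic ester synthesis). C5 is untouched because its hydrogen is not α to a carbonyl group; C6 forms as a mixture of epimers that step 14 erases, and the descriptor at C5 changes from S to R only because the priorities change.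

Step 14
Reactants: 20 (5R)-3,4-dimethoxy-2-methyl-5-(5-phenylpentyl)-5,6,7,8-tetrahydroquinoline-6-carboxylic acid
Product: 22 (5R)-3,4-dimethoxy-2-methyl-5-(5-phenylpentyl)-5,6,7,8-tetrahydroquinoline, via thiohydroxamate ester 21 (not isolated)
Conditions: N-hydroxypyridine-2-thione, DCC, DMAP (cat.), CH2Cl2, rt, dark; then t-BuSH (10 equiv), visible light, rt
Reagents that add atoms: none
Why: Barton reductive decarboxylation; the N–O bond of the thiohydroxamate ester breaks under light, the carboxyl radical loses CO2, and the secondary C6 radical takes a hydrogen atom from the thiol. A radical at C6 cannot invert C5.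

Step 15
Reactants: 22 (5R)-3,4-dimethoxy-2-methyl-5-(5-phenylpentyl)-5,6,7,8-tetrahydroquinoline
Product: 23 (5R)-3,4-dimethoxy-2-methyl-5-(5-phenylpentyl)-5,6,7,8-tetrahydroquinoline 1-oxide
Conditions: mCPBA (1.1 equiv), CH2Cl2, 0 °C to rt
Reagents that add atoms: 3-chloroperoxybenzoic acid, OOC(=O)c1cccc(Cl)c1
Why: N-Oxidation of the electron-rich pyridine by the peracid; no alkene or other oxidisable group is left, and the oxidation is placed last because the N-oxide would not survive the hydrogenation, the metal-catalysed steps or the radical reduction.

## Compound list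

1 | 3-methoxy-2-methylpyridin-4(1H)-one | COc1c(C)[nH]ccc1=O | starting material
2 | 5-bromo-3-methoxy-2-methylpyridin-4(1H)-one | COc1c(C)[nH]cc(Br)c1=O | intermediate
3 | 5-bromo-4-chloro-3-methoxy-2-methylpyridine | COc1c(C)ncc(Br)c1Cl | intermediate
4 | 5-bromo-3,4-dimethoxy-2-methylpyridine | COc1c(C)ncc(Br)c1OC | intermediate
5 | (3-bromo-4,5-dimethoxy-6-methylpyridin-2-yl)magnesium chloride (as its LiCl complex) | COc1c(C)nc([Mg]Cl)c(Br)c1OC | intermediate
6 | 3-bromo-2-iodo-4,5-dimethoxy-6-methylpyridine | COc1c(C)nc(I)c(Br)c1OC | intermediate
7 | 2-ethenyl-4,4,5,5-tetramethyl-1,3,2-dioxaborolane | C=CB1OC(C)(C)C(C)(C)O1 | starting material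
8 | 3-bromo-2-ethenyl-4,5-dimethoxy-6-methylpyridine | C=Cc1nc(C)c(OC)c(OC)c1Br | intermediate
9 | dimethyl malonate | COC(=O)CC(=O)OC | starting material
10 | dimethyl 2-[2-(3-bromo-4,5-dimethoxy-6-methylpyridin-2-yl)ethyl]propanedioate | COC(=O)C(CCc1nc(C)c(OC)c(OC)c1Br)C(=O)OC | intermediate
11 | (E)-tert-butyldimethyl{[3-(4,4,5,5-tetramethyl-1,3,2-dioxaborolan-2-yl)prop-2-en-1-yl]oxy}silane | CC(C)(C)[Si](C)(C)OC/C=C/B1OC(C)(C)C(C)(C)O1 | starting material
12 | dimethyl 2-{2-[3-[(1E)-3-{[tert-butyl(dimethyl)silyl]oxy}prop-1-en-1-yl]-4,5-dimethoxy-6-methylpyridin-2-yl]ethyl}propanedioate | CC(C)(C)[Si](C)(C)OC/C=C/c1c(OC)c(OC)c(C)nc1CCC(C(=O)OC)C(=O)OC | intermediate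
13 | dimethyl 2-{2-[3-[(1E)-3-hydroxyprop-1-en-1-yl]-4,5-dimethoxy-6-methylpyridin-2-yl]ethyl}propanedioate | OC/C=C/c1c(OC)c(OC)c(C)nc1CCC(C(=O)OC)C(=O)OC | intermediate
14 | dimethyl 2-{2-[4,5-dimethoxy-3-[(1E)-3-(methoxycarbonyloxy)prop-1-en-1-yl]-6-methylpyridin-2-yl]ethyl}propanedioate | COC(=O)OC/C=C/c1c(OC)c(OC)c(C)nc1CCC(C(=O)OC)C(=O)OC | intermediate
15 | dimethyl (5S)-5-ethenyl-3,4-dimethoxy-2-methyl-7,8-dihydroquinoline-6,6(5H)-dicarboxylate | COc1c(OC)c(C)nc2c1[C@H](C=C)C(C(=O)OC)(C(=O)OC)CC2 | intermediate
16 | 5-phenylpent-1-ene | C=CCCCc1ccccc1 | starting material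
17 | dimethyl (5S)-3,4-dimethoxy-2-methyl-5-[(1E)-5-phenylpent-1-en-1-yl]-7,8-dihydroquinoline-6,6(5H)-dicarboxylate | COc1c(OC)c(C)nc2c1[C@H](/C=C/CCCc1ccccc1)C(C(=O)OC)(C(=O)OC)CC2 | intermediate
18 | dimethyl (5S)-3,4-dimethoxy-2-methyl-5-(5-phenylpentyl)-7,8-dihydroquinoline-6,6(5H)-dicarboxylate | COc1c(OC)c(C)nc2c1[C@H](CCCCCc1ccccc1)C(C(=O)OC)(C(=O)OC)CC2 | intermediate
19 | (5S)-3,4-dimethoxy-2-methyl-5-(5-phenylpentyl)-7,8-dihydroquinoline-6,6(5H)-dicarboxylic acid | COc1c(OC)c(C)nc2c1[C@H](CCCCCc1ccccc1)C(C(=O)O)(C(=O)O)CC2 | intermediate
20 | (5R)-3,4-dimethoxy-2-methyl-5-(5-phenylpentyl)-5,6,7,8-tetrahydroquinoline-6-carboxylic acid (both C6 epimers) | COc1c(OC)c(C)nc2c1[C@H](CCCCCc1ccccc1)C(C(=O)O)CC2 | intermediate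
21 | 2-thioxopyridin-1(2H)-yl (5R)-3,4-dimethoxy-2-methyl-5-(5-phenylpentyl)-5,6,7,8-tetrahydroquinoline-6-carboxylate (both C6 epimers) | COc1c(OC)c(C)nc2c1[C@H](CCCCCc1ccccc1)C(C(=O)On1ccccc1=S)CC2 | intermediate
22 | (5R)-3,4-dimethoxy-2-methyl-5-(5-phenylpentyl)-5,6,7,8-tetrahydroquinoline | COc1c(OC)c(C)nc2c1[C@H](CCCCCc1ccccc1)CCC2 | intermediate
23 | (5R)-3,4-dimethoxy-2-methyl-5-(5-phenylpentyl)-5,6,7,8-tetrahydroquinoline 1-oxide | COc1c(OC)c(C)[n+]([O-])c2c1[C@H](CCCCCc1ccccc1)CCC2 | target

## Step count and least certain steps

Total step count: 15. Longest linear sequence: 15 steps, from 1 to 23; compounds 7, 9, 11 and 16 are bought.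

**Step 10 (key step).** The most likely failure is poor enantioface discrimination together with slow ionisation, because the allyl unit carries an aryl group with two ortho substituents, a pattern that is demanding for this catalyst family. Intermolecular alkylation could also compete if the ring closure is slow. The fallback forms the same C5–C6 bond by iminium catalysis and sets out from 13.
- Oxidation of 13 with MnO2 in CH2Cl2 should give the enal dimethyl 2-{2-[4,5-dimethoxy-6-methyl-3-[(1E)-3-oxoprop-1-en-1-yl]pyridin-2-yl]ethyl}propanedioate F1.
- Intramolecular Michael addition of the malonate under (S)-α,α-diphenylprolinol trimethylsilyl ether and benzoic acid should close the ring to the aldehyde dimethyl (5S)-3,4-dimethoxy-2-methyl-5-(2-oxoethyl)-7,8-dihydroquinoline-6,6(5H)-dicarboxylate F2. The catalyst enantiomer is chosen from its usual shielding model.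
- Wittig reaction with the ylide made from (3-phenylpropyl)triphenylphosphonium bromide and NaN(SiMe3)2 should give the alkene dimethyl (5S)-3,4-dimethoxy-2-methyl-5-[(2Z)-5-phenylpent-2-en-1-yl]-7,8-dihydroquinoline-6,6(5H)-dicarboxylate F3.
- Hydrogenation over Pt/C comes back to the route at 18.

**Step 4.** The risk is competing deprotonation of the C2 methyl group, which is a picoline-type C–H acid, and elimination from 5 to a pyridyne if the temperature rises. The fallback replaces metalation by a radical C–H alkylation and sets out from 4. Conjugate addition of 9 to tert-butyl acrylate gives the triester 1-tert-butyl 3,3-dimethyl propane-1,3,3-tricarboxylate F4. Cleavage of the tert-butyl ester with trifluoroacetic acid gives the acid 5-methoxy-4-(methoxycarbonyl)-5-oxopentanoic acid F5. Minisci decarboxylative alkylation of 4 with this acid (AgNO3 cat., (NH4)2S2O8, trifluoroacetic acid, CH2Cl2/H2O, 40 °C) attacks the only free ring position and comes back to the route at 10, bypassing 6 and 8.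

**Step 7.** After oxidative addition, the arylpalladium intermediate could be trapped by the tethered malonate (five-membered C-arylation), or the esters could be partly hydrolysed by the aqueous base. The fallback is a base-free Stille coupling. It sets out from 10 and uses (E)-3-(tributylstannyl)prop-2-en-1-ol, Pd(PPh3)4 and CuI in toluene at 100 °C. It comes back to the route at 13 and makes the silyl ether unnecessary.

**Step 11.** Metathesis may be sluggish at a vinyl group flanked by the branched C5 and the quaternary C6, while homodimerisation of 16 consumes catalyst. The fallback builds the chain by sp3–sp3 coupling and sets out from 15. Hydroboration with 9-BBN gives the alkylborane dimethyl (5S)-5-[2-(9-borabicyclo[3.3.1]nonan-9-yl)ethyl]-3,4-dimethoxy-2-methyl-7,8-dihydroquinoline-6,6(5H)-dicarboxylate F6. This is coupled in the same flask with (3-bromopropyl)benzene (Pd(OAc)2, PCy3, K3PO4·H2O, THF, rt). The sequence comes back to the route at 18 and needs no hydrogenation.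

**Step 13.** Hydrolysis may stop at the half-ester, because the second ester is shielded by the quaternary centre and the neighbouring carboxylate. The fallback sets out from 18 and removes one ester by attack at its methyl group. Krapcho dealkoxycarbonylation (LiCl, wet DMSO, 150 °C) gives the monoester methyl (5R)-3,4-dimethoxy-2-methyl-5-(5-phenylpentyl)-5,6,7,8-tetrahydroquinoline-6-carboxylate F7. Its unhindered ester is saponified with LiOH in THF/H2O, coming back to the route at 20. The reaction time at 150 °C has to be kept short, because chloride can also demethylate the 4-methoxy group.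

## Further compounds

F1 | step 10 | dimethyl 2-{2-[4,5-dimethoxy-6-methyl-3-[(1E)-3-oxoprop-1-en-1-yl]pyridin-2-yl]ethyl}propanedioate | COc1c(OC)c(C)nc(CCC(C(=O)OC)C(=O)OC)c1/C=C/C=O
F2 | step 10 | dimethyl (5S)-3,4-dimethoxy-2-methyl-5-(2-oxoethyl)-7,8-dihydroquinoline-6,6(5H)-dicarboxylate | COc1c(OC)c(C)nc2c1[C@H](CC=O)C(C(=O)OC)(C(=O)OC)CC2
F3 | step 10 | dimethyl (5S)-3,4-dimethoxy-2-methyl-5-[(2Z)-5-phenylpent-2-en-1-yl]-7,8-dihydroquinoline-6,6(5H)-dicarboxylate | COc1c(OC)c(C)nc2c1[C@H](C/C=C\CCc1ccccc1)C(C(=O)OC)(C(=O)OC)CC2
F4 | step 4 | 1-tert-butyl 3,3-dimethyl propane-1,3,3-tricarboxylate | CC(C)(C)OC(=O)CCC(C(=O)OC)C(=O)OC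
F5 | step 4 | 5-methoxy-4-(methoxycarbonyl)-5-oxopentanoic acid | OC(=O)CCC(C(=O)OC)C(=O)OC
F0 | step 7 | none | none
F6 | step 11 | dimethyl (5S)-5-[2-(9-borabicyclo[3.3.1]nonan-9-yl)ethyl]-3,4-dimethoxy-2-methyl-7,8-dihydroquinoline-6,6(5H)-dicarboxylate | COc1c(OC)c(C)nc2c1[C@H](CCB3C4CCCC3CCC4)C(C(=O)OC)(C(=O)OC)CC2
F7 | step 13 | methyl (5R)-3,4-dimethoxy-2-methyl-5-(5-phenylpentyl)-5,6,7,8-tetrahydroquinoline-6-carboxylate (both C6 epimers) | COc1c(OC)c(C)nc2c1[C@H](CCCCCc1ccccc1)C(C(=O)OC)CC2
A1 | alternative 1 | (5R)-3-methoxy-2-methyl-5-(5-phenylpentyl)-5,6,7,8-tetrahydro-4H-chromen-4-one | COc1c(C)oc2c(c1=O)[C@H](CCCCCc1ccccc1)CCC2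
A2 | alternative 1 | 5-methoxy-2,2,6-trimethyl-4H-1,3-dioxin-4-one | COC1=C(C)OC(C)(C)OC1=O
A3 | alternative 1 | 2-methoxybut-1-ene-1,3-dione | CC(=O)C(OC)=C=O
A4 | alternative 1 | trimethyl{[(3R)-3-(5-phenylpentyl)cyclohex-1-en-1-yl]oxy}silane | C[Si](C)(C)OC1=C[C@H](CCCCCc2ccccc2)CCC1
A5 | alternative 2 | ethyl (2E)-2-(3,4-dimethoxy-2-methyl-7,8-dihydroquinolin-5(6H)-ylidene)acetate | CCOC(=O)/C=C1\CCCc2nc(C)c(OC)c(OC)c21
A6 | alternative 2 | 5-iodo-3,4-dimethoxy-2-methylpyridine | COc1c(I)cnc(C)c1OC
A7 | alternative 2 | ethyl (2E)-6-bromohex-2-enoate | CCOC(=O)/C=C/CCCBr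
A8 | alternative 3 | (5R)-5-ethenyl-3,4-dimethoxy-2-methyl-5,8-dihydroquinoline | COc1c(OC)c(C)nc2c1[C@H](C=C)C=CC2
A9 | alternative 3 | 3,4-dimethoxy-2-methyl-5-(penta-1,4-dien-3-yl)-6-(prop-2-en-1-yl)pyridine | C=CCc1nc(C)c(OC)c(OC)c1C(C=C)C=C
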